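At 10.0 h in the beta run there is less isomer of the product (10.7%) than target (19.6%), but their ratio r, isomer of the product over target, has been climbing, so the pace of that climb is what to watch in the flask at 0.22 M.

| setting | beta | eta | flask |
|---|---|---|---|
| substrate | 0.11 M | 0.44 M | 0.22 M |
| remark | run made earlier | run made earlier |  |
| time |  |  | 15 h |

| run | time / h | isomer of the product / % | target / % |
|---|---|---|---|
| beta | 2.00 | 3.4 | 31.4 |
| beta | 4.00 | 7.0 | 36.8 |
| beta | 5.00 | 7.8 | 35.7 |
| beta | 8.00 | 10.3 | 26.3 |
| beta | 10.0 | 10.7 | 19.6 |
| eta | 0.667 | 0.9 | 14.6 |
| eta | 1.33 | 1.4 | 24.6 |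
| eta | 2.50 | 4.0 | 34.1 |
| eta | 5.00 | 7.6 | 35.5 |
| eta | 10.0 | 11.1 | 19.6 |

(each reading ± 0.3 percentage points)

1. ratio of isomer of the product to target at 5.0 min
2. ratio of isomer of the product to target at 15 h
3. which of isomer of the product and target there is more of at 15 h

- the numbers in the tables scatter by 0.3 percentage points (one standard deviation)

Step 1: with substrate to target as the one process, r is zero. The beta and eta runs show target at 19.6% and 19.6% at 10.0 h, although their charges differ by a factor of 4.00, so I read both runs as one first-order curve and apply it to the flask.

Step 2: add the isomer of the product. A first-order stream running parallel to the making of target from the start holds r flat while target is not lost, but in the beta run r goes from 0.108 at 2.00 h to 0.190 at 4.00 h. I therefore read an induction period, with r proportional to time. The first beta reading gives a slope of 0.0541 /h, so I expect r of 0.00451 at 5.0 min in the flask.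

Step 3: add the loss of target. In the beta and eta runs target falls after 5.00 h while the isomer of the product creeps upward, so I take r to grow by a fixed factor per hour. Between 5.00 h and 10.0 h, the beta run gives 0.183 /h and the eta run 0.195 /h. Their mean, 0.189 /h, is the drift g, the slope of ln r against time. Starting from the mean r of 0.556 at 10.0 h, I expect r to reach one near 13.1 h and 1.43 at 15 h.

The forecast, which differs from my reckoning, gives 0.03 at 5.0 min, reading the early ratio as “a small direct route from substrate”, and 1.15 at 15 h, with isomer of the product ahead.

The flask gives 0.00474 at 5.0 min and 1.39 at 15 h, with isomer of the product ahead, 11.6% against 8.29% of target. The two stand level in the flask at 13.2 h. Carrying g from that level point over the remaining 1.80 h gives r of 1.41.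

    substrate ⇌ other conformer (K = 2.89, k = 7.99 × 10⁻⁴ /min)
    substrate → target (k = 0.00438 /min)
    other conformer → isomer of the product (k = 0.0105 /min)
    other conformer ⇌ third conformer (K = 2.31, k = 0.00265 /min)
    third conformer → third product (k = 0.0242 /min)
    other conformer ⇌ dormant form (K = 1.75, k = 6.73 × 10⁻⁴ /min)
    target → over-reaction product (k = 0.00360 /min)

In a neighbour flask with 0.13 M of substrate, I carry the same g and the same r at 10.0 h, which gives 1.43 at 15 h. The computed ratio there is 1.39.

The numbers in the tables stem from a simulated flask with constants of no real substance.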